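**Strategy.** The plan rests on opening ring C of the eriodictyol unit at O1–C2: that bond lies β to the C4 ketone, and C3, which carries the naringenin C8'' aryl group, is α to it. The precursor is therefore an open (E)-α-aryl-2'-hydroxychalcone with the complete (2''R)-naringenin unit on its α-carbon. A cinchona amine–thiourea closes the pyranone ring by a biomimetic, chalcone-isomerase-like 6-endo oxa-Michael addition, setting C2 under catalyst control, while the acidic C3–H settles trans by equilibration. The naringenin unit is built first by the same type of ring closure; its 8-allyl group, placed by Claisen rearrangement, supplies C3 and C4.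

Key step: step 11

Remark: rotation about the hindered C3–C8'' bond is taken as fast enough that the rotamers are one compound, so only the three sp3 centres need control.

**Step 1**
Reactants: 1 1-[2,4-bis(benzyloxy)-6-hydroxyphenyl]ethanone; 2 allyl bromide
Product: 3 1-[2-(allyloxy)-4,6-bis(benzyloxy)phenyl]ethanone
Conditions: K2CO3, KI (cat.), DMF, 60 °C
Reagents that add atoms: none
Why: Williamson O-alkylation of the only free (hydrogen-bonded) phenol, which warm K2CO3/DMF is known to force.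

**Step 2**
Reactants: 3 1-[2-(allyloxy)-4,6-bis(benzyloxy)phenyl]ethanone
Product: 5 1-[3-allyl-4,6-bis(benzyloxy)-2-hydroxyphenyl]ethanone, via ortho-dienone 4 (not isolated)
Conditions: N,N-diethylaniline, 190 °C, sealed tube
Reagents that add atoms: none
Why: Aromatic Claisen rearrangement ([3,3]-sigmatropic) can deliver the allyl group only to C3', the single unsubstituted ortho carbon, and dienone 4 tautomerizes to the phenol, which places the free OH next to the new carbon substituent.

**Step 3**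
Reactants: 5 1-[3-allyl-4,6-bis(benzyloxy)-2-hydroxyphenyl]ethanone
Product: 6 tert-butyl 3-[3-allyl-4,6-bis(benzyloxy)-2-hydroxyphenyl]-3-oxopropanoate
Conditions: LiN(SiMe3)2 (3.2 equiv), THF, −78 °C; Boc2O, −78 to 0 °C; aq. NH4Cl
Reagents that add atoms: di-tert-butyl dicarbonate (Boc2O), CC(C)(C)OC(=O)OC(=O)OC(C)(C)C
Why: Claisen-type C-acylation of the phenoxide–enolate dianion, in which any aryl carbonate formed at oxygen is carried to carbon by Baker–Venkataraman-type acyl transfer and the bulky tert-butyl ester resists lactonization to a 4-hydroxycoumarin.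

**Step 4**
Reactants: 6 tert-butyl 3-[3-allyl-4,6-bis(benzyloxy)-2-hydroxyphenyl]-3-oxopropanoate; 7 4-(benzyloxy)benzaldehyde
Product: 8 tert-butyl 2-[3-allyl-4,6-bis(benzyloxy)-2-hydroxybenzoyl]-3-[4-(benzyloxy)phenyl]prop-2-enoate
Conditions: piperidine (20 mol%), AcOH (20 mol%), toluene, 4 Å molecular sieves, 60 °C
Reagents that add atoms: none
Why: Knoevenagel condensation of the active methylene group with the aromatic aldehyde gives the tert-butyl alkylidene β-ketoester, a substrate class known to be isolable with its phenol free.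

**Step 5**
Reactants: 8 tert-butyl 2-[3-allyl-4,6-bis(benzyloxy)-2-hydroxybenzoyl]-3-[4-(benzyloxy)phenyl]prop-2-enoate
Product: 10 (2R)-8-allyl-5,7-bis(benzyloxy)-2-[4-(benzyloxy)phenyl]chroman-4-one, via tert-butyl flavanone-3-carboxylate 9 (not isolated)
Conditions: quinine-derived thiourea 1-[3,5-bis(trifluoromethyl)phenyl]-3-[(8S,9S)-6'-methoxycinchonan-9-yl]thiourea (10 mol%), toluene, −25 °C; then TsOH·H2O (0.5 equiv), 80 °C
Reagents that add atoms: none
Why: Known thiourea–tertiary amine catalysed enantioselective intramolecular oxa-Michael addition of alkylidene β-ketoesters, in which two-point binding of the β-ketoester and deprotonation of the phenol by the quinuclidine should set C2 as (R) under catalyst control (the sense is assigned by analogy, and the quinidine-derived pseudoenantiomer gives the other series), after which acid removes the ester by loss of isobutene and decarboxylation and so erases the C3 centre.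

**Step 6**
Reactants: 10 (2R)-8-allyl-5,7-bis(benzyloxy)-2-[4-(benzyloxy)phenyl]chroman-4-one
Product: 12 2-[(2R)-5,7-bis(benzyloxy)-2-[4-(benzyloxy)phenyl]-4-oxochroman-8-yl]acetaldehyde, via vicinal diol 11 (not isolated)
Conditions: OsO4 (2 mol%), NaIO4 (4 equiv), 2,6-lutidine, 1,4-dioxane/H2O (3:1), rt
Reagents that add atoms: OsO4 (osmium tetroxide, catalytic carrier of the oxygen), O=[Os](=O)(=O)=O; NaIO4 (sodium periodate, stoichiometric oxidant), [Na+].[O-]I(=O)(=O)=O
Why: Lemieux–Johnson oxidation cleaves the only alkene under buffered neutral conditions that spare the benzyl ethers, the ketone and C2, and because the ring oxygen O1 is already tied up the arylacetaldehyde cannot form a lactol.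

**Step 7**
Reactants: 12 2-[(2R)-5,7-bis(benzyloxy)-2-[4-(benzyloxy)phenyl]-4-oxochroman-8-yl]acetaldehyde; 13 3,4-bis(benzyloxy)benzaldehyde
Product: 14 (E)-2-[(2R)-5,7-bis(benzyloxy)-2-[4-(benzyloxy)phenyl]-4-oxochroman-8-yl]-3-[3,4-bis(benzyloxy)phenyl]prop-2-enal
Conditions: pyrrolidine (20 mol%), PhCO2H (20 mol%), CH2Cl2, rt; 13 in excess (1.5 equiv), 12 added slowly
Reagents that add atoms: none
Why: Amine-catalysed crossed aldol condensation, in which the enamine of the only enolizable aldehyde adds to non-enolizable 13 and water is lost, should give the thermodynamic (E)-enal (formyl trans to the β-aryl group) while the much less acidic flavanone C3''–H2 stays untouched at room temperature.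

**Step 8**
Reactants: 14 (E)-2-[(2R)-5,7-bis(benzyloxy)-2-[4-(benzyloxy)phenyl]-4-oxochroman-8-yl]-3-[3,4-bis(benzyloxy)phenyl]prop-2-enal
Product: 15 (E)-2-[(2R)-5,7-bis(benzyloxy)-2-[4-(benzyloxy)phenyl]-4-oxochroman-8-yl]-3-[3,4-bis(benzyloxy)phenyl]prop-2-enoic acid
Conditions: NaClO2, NaH2PO4, 2-methyl-2-butene, t-BuOH/THF/H2O, 0 °C to rt
Reagents that add atoms: NaClO2 (sodium chlorite), [Na+].[O-]Cl=O
Why: Pinnick oxidation is selective for aldehydes, enals included, and the alkene scavenger traps HOCl before it can chlorinate the electron-rich rings.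

**Step 9**
Reactants: 15 (E)-2-[(2R)-5,7-bis(benzyloxy)-2-[4-(benzyloxy)phenyl]-4-oxochroman-8-yl]-3-[3,4-bis(benzyloxy)phenyl]prop-2-enoic acid; 16 1,3,5-tris(benzyloxy)benzene
Product: 18 (E)-2-[(2R)-5,7-bis(benzyloxy)-2-[4-(benzyloxy)phenyl]-4-oxochroman-8-yl]-3-[3,4-bis(benzyloxy)phenyl]-1-[2,4,6-tris(benzyloxy)phenyl]prop-2-en-1-one, via mixed trifluoroacetic anhydride 17 (not isolated)
Conditions: (CF3CO)2O (4 equiv), CH2Cl2, 0 °C; then 16 (1.5 equiv), 0 °C to rt
Reagents that add atoms: none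
Why: Friedel–Crafts acylation through the mixed trifluoroacetic anhydride, which acylates phloroglucinol triethers without a Lewis acid so that the benzyl ethers survive; the three positions of 16 are equivalent, the product ketone is deactivated against a second acylation, and the (E)-geometry keeps the acyl carbon away from the β-aryl ring.

**Step 10**
Reactants: 18 (E)-2-[(2R)-5,7-bis(benzyloxy)-2-[4-(benzyloxy)phenyl]-4-oxochroman-8-yl]-3-[3,4-bis(benzyloxy)phenyl]-1-[2,4,6-tris(benzyloxy)phenyl]prop-2-en-1-one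
Product: 19 (E)-1-[2,4-bis(benzyloxy)-6-hydroxyphenyl]-2-[(2R)-7-(benzyloxy)-2-[4-(benzyloxy)phenyl]-5-hydroxy-4-oxochroman-8-yl]-3-[3,4-bis(benzyloxy)phenyl]prop-2-en-1-one
Conditions: BCl3 (2.4 equiv, 1 M in CH2Cl2), CH2Cl2, −78 °C; cold water quench; used at once
Reagents that add atoms: none
Why: Chelation-controlled cleavage by BCl3 removes one benzyl ether next to each ketone through a six-membered boron chelate, which stops further cleavage on that ring and holds the new phenol until the cold quench.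

**Step 11**
Reactants: 19 (E)-1-[2,4-bis(benzyloxy)-6-hydroxyphenyl]-2-[(2R)-7-(benzyloxy)-2-[4-(benzyloxy)phenyl]-5-hydroxy-4-oxochroman-8-yl]-3-[3,4-bis(benzyloxy)phenyl]prop-2-en-1-one
Product: 21 (2R,3S)-5,7-bis(benzyloxy)-3-[(2R)-7-(benzyloxy)-2-[4-(benzyloxy)phenyl]-5-hydroxy-4-oxochroman-8-yl]-2-[3,4-bis(benzyloxy)phenyl]chroman-4-one, via chromen-4-ol enol 20 (not isolated)
Conditions: quinine-derived thiourea 1-[3,5-bis(trifluoromethyl)phenyl]-3-[(8S,9S)-6'-methoxycinchonan-9-yl]thiourea (10–20 mol%), toluene, −20 °C; then rt until C3 equilibration is complete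
Reagents that add atoms: none
Why: Proposed new method: the quinuclidine nitrogen deprotonates the hydrogen-bonded 2'-OH of 19 while the thiourea binds the enone carbonyl, and the phenoxide adds to the β-carbon (future C2) to give enol 20, which ketonizes; the closest known reaction type is the cinchona-thiourea-catalysed enantioselective oxa-Michael cyclization of 2'-hydroxychalcone-type enones to flavanones (step 5), not yet shown for α-aryl chalcones that lack a second activating group. The dihydropyranone ring closes by a 6-endo-trig oxa-conjugate addition that forms the O1–C2 bond. C2 is set by the catalyst, which should shield the same enone face as in step 5 because both closures have the same topology (phenoxide, enone and β-aryl group in the same arrangement), giving (2R); C3 is set by thermodynamic control, since its proton is α to the C4 ketone and is equilibrated by the amine to the 2,3-trans isomer with both aryl groups equatorial. The step needs face selectivity at the β-carbon without uncatalysed closure or retro-addition, and the single free ortho phenol (the other ortho oxygen is benzylated), its hydrogen bond to the ketone, the defined (E)-geometry and the bulky α-aryl group, which slows the background reaction, are expected to secure this. The remote C2'' centre and the hydrogen-bonded 5''-OH of the naringenin unit are spectators under these weakly basic conditions.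

**Step 12**
Reactants: 21 (2R,3S)-5,7-bis(benzyloxy)-3-[(2R)-7-(benzyloxy)-2-[4-(benzyloxy)phenyl]-5-hydroxy-4-oxochroman-8-yl]-2-[3,4-bis(benzyloxy)phenyl]chroman-4-one
Product: 22 (2R,3S)-2-(3,4-dihydroxyphenyl)-5,7-dihydroxy-3-[(2R)-5,7-dihydroxy-2-(4-hydroxyphenyl)-4-oxochroman-8-yl]chroman-4-one
Conditions: H2 (1 atm), 10% Pd/C, EtOAc/MeOH (1:1), rt; neutral work-up
Reagents that add atoms: none
Why: Hydrogenolysis of the six aryl benzyl ethers over Pd/C under neutral conditions should leave the aryl ketones, the slower-reacting secondary benzylic C2–O1 bonds and the three stereocentres intact.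

**Compound list**

1 | 1-[2,4-bis(benzyloxy)-6-hydroxyphenyl]ethanone | CC(=O)c1c(O)cc(OCc2ccccc2)cc1OCc1ccccc1 | starting material
2 | allyl bromide | C=CCBr | starting material
3 | 1-[2-(allyloxy)-4,6-bis(benzyloxy)phenyl]ethanone | CC(=O)c1c(OCC=C)cc(OCc2ccccc2)cc1OCc1ccccc1 | intermediate
4 | 2-acetyl-6-allyl-3,5-bis(benzyloxy)cyclohexa-2,4-dien-1-one (ortho-dienone, racemic at C6) | CC(=O)C1=C(OCc2ccccc2)C=C(OCc2ccccc2)C(CC=C)C1=O | intermediate
5 | 1-[3-allyl-4,6-bis(benzyloxy)-2-hydroxyphenyl]ethanone | CC(=O)c1c(O)c(CC=C)c(OCc2ccccc2)cc1OCc1ccccc1 | intermediate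
6 | tert-butyl 3-[3-allyl-4,6-bis(benzyloxy)-2-hydroxyphenyl]-3-oxopropanoate | CC(C)(C)OC(=O)CC(=O)c1c(O)c(CC=C)c(OCc2ccccc2)cc1OCc1ccccc1 | intermediate
7 | 4-(benzyloxy)benzaldehyde | O=Cc1ccc(OCc2ccccc2)cc1 | starting material
8 | tert-butyl 2-[3-allyl-4,6-bis(benzyloxy)-2-hydroxybenzoyl]-3-[4-(benzyloxy)phenyl]prop-2-enoate (mixture of alkene isomers) | CC(C)(C)OC(=O)C(=Cc1ccc(OCc2ccccc2)cc1)C(=O)c1c(O)c(CC=C)c(OCc2ccccc2)cc1OCc1ccccc1 | intermediate
9 | tert-butyl (2R,3S)-8-allyl-5,7-bis(benzyloxy)-2-[4-(benzyloxy)phenyl]-4-oxochromane-3-carboxylate (trans keto form) | O=C1[C@@H](C(=O)OC(C)(C)C)[C@H](c2ccc(OCc3ccccc3)cc2)Oc2c1c(OCc1ccccc1)cc(OCc1ccccc1)c2CC=C | intermediate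
10 | (2R)-8-allyl-5,7-bis(benzyloxy)-2-[4-(benzyloxy)phenyl]chroman-4-one | O=C1C[C@H](c2ccc(OCc3ccccc3)cc2)Oc2c1c(OCc1ccccc1)cc(OCc1ccccc1)c2CC=C | intermediate
11 | (2R)-5,7-bis(benzyloxy)-2-[4-(benzyloxy)phenyl]-8-(2,3-dihydroxypropyl)chroman-4-one (both carbinol epimers) | O=C1C[C@H](c2ccc(OCc3ccccc3)cc2)Oc2c1c(OCc1ccccc1)cc(OCc1ccccc1)c2CC(O)CO | intermediate
12 | 2-[(2R)-5,7-bis(benzyloxy)-2-[4-(benzyloxy)phenyl]-4-oxochroman-8-yl]acetaldehyde | O=C1C[C@H](c2ccc(OCc3ccccc3)cc2)Oc2c1c(OCc1ccccc1)cc(OCc1ccccc1)c2CC=O | intermediate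
13 | 3,4-bis(benzyloxy)benzaldehyde | O=Cc1ccc(OCc2ccccc2)c(OCc2ccccc2)c1 | starting material
14 | (E)-2-[(2R)-5,7-bis(benzyloxy)-2-[4-(benzyloxy)phenyl]-4-oxochroman-8-yl]-3-[3,4-bis(benzyloxy)phenyl]prop-2-enal | O=C/C(=C/c1ccc(OCc2ccccc2)c(OCc2ccccc2)c1)c1c(OCc2ccccc2)cc(OCc2ccccc2)c2c1O[C@@H](c1ccc(OCc3ccccc3)cc1)CC2=O | intermediate
15 | (E)-2-[(2R)-5,7-bis(benzyloxy)-2-[4-(benzyloxy)phenyl]-4-oxochroman-8-yl]-3-[3,4-bis(benzyloxy)phenyl]prop-2-enoic acid | OC(=O)/C(=C/c1ccc(OCc2ccccc2)c(OCc2ccccc2)c1)c1c(OCc2ccccc2)cc(OCc2ccccc2)c2c1O[C@@H](c1ccc(OCc3ccccc3)cc1)CC2=O | intermediate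
16 | 1,3,5-tris(benzyloxy)benzene | c1ccc(COc2cc(OCc3ccccc3)cc(OCc3ccccc3)c2)cc1 | starting material
17 | mixed anhydride of 15 with trifluoroacetic acid | O=C(OC(=O)C(F)(F)F)/C(=C/c1ccc(OCc2ccccc2)c(OCc2ccccc2)c1)c1c(OCc2ccccc2)cc(OCc2ccccc2)c2c1O[C@@H](c1ccc(OCc3ccccc3)cc1)CC2=O | intermediate
18 | (E)-2-[(2R)-5,7-bis(benzyloxy)-2-[4-(benzyloxy)phenyl]-4-oxochroman-8-yl]-3-[3,4-bis(benzyloxy)phenyl]-1-[2,4,6-tris(benzyloxy)phenyl]prop-2-en-1-one | O=C(c1c(OCc2ccccc2)cc(OCc2ccccc2)cc1OCc1ccccc1)/C(=C/c1ccc(OCc2ccccc2)c(OCc2ccccc2)c1)c1c(OCc2ccccc2)cc(OCc2ccccc2)c2c1O[C@@H](c1ccc(OCc3ccccc3)cc1)CC2=O | intermediate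
19 | (E)-1-[2,4-bis(benzyloxy)-6-hydroxyphenyl]-2-[(2R)-7-(benzyloxy)-2-[4-(benzyloxy)phenyl]-5-hydroxy-4-oxochroman-8-yl]-3-[3,4-bis(benzyloxy)phenyl]prop-2-en-1-one | O=C(c1c(O)cc(OCc2ccccc2)cc1OCc1ccccc1)/C(=C/c1ccc(OCc2ccccc2)c(OCc2ccccc2)c1)c1c(OCc2ccccc2)cc(O)c2c1O[C@@H](c1ccc(OCc3ccccc3)cc1)CC2=O | intermediate
20 | (2R)-7-(benzyloxy)-2-[4-(benzyloxy)phenyl]-8-[(2S)-5,7-bis(benzyloxy)-2-[3,4-bis(benzyloxy)phenyl]-4-hydroxy-2H-chromen-3-yl]-5-hydroxychroman-4-one (enol; C2 has the same spatial arrangement as in 21, the descriptor changes by the sequence rule) | O=C1C[C@H](c2ccc(OCc3ccccc3)cc2)Oc2c1c(O)cc(OCc1ccccc1)c2C1=C(O)c2c(OCc3ccccc3)cc(OCc3ccccc3)cc2O[C@H]1c1ccc(OCc2ccccc2)c(OCc2ccccc2)c1 | intermediate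
21 | (2R,3S)-5,7-bis(benzyloxy)-3-[(2R)-7-(benzyloxy)-2-[4-(benzyloxy)phenyl]-5-hydroxy-4-oxochroman-8-yl]-2-[3,4-bis(benzyloxy)phenyl]chroman-4-one | O=C1C[C@H](c2ccc(OCc3ccccc3)cc2)Oc2c1c(O)cc(OCc1ccccc1)c2[C@@H]1C(=O)c2c(OCc3ccccc3)cc(OCc3ccccc3)cc2O[C@H]1c1ccc(OCc2ccccc2)c(OCc2ccccc2)c1 | intermediate
22 | (2R,3S)-2-(3,4-dihydroxyphenyl)-5,7-dihydroxy-3-[(2R)-5,7-dihydroxy-2-(4-hydroxyphenyl)-4-oxochroman-8-yl]chroman-4-one | O=C1C[C@H](c2ccc(O)cc2)Oc2c1c(O)cc(O)c2[C@@H]1C(=O)c2c(O)cc(O)cc2O[C@H]1c1ccc(O)c(O)c1 | target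

**Step count and risks**

Total step count: 12. Longest linear sequence: 12 steps (1 to 22); compounds 2, 7, 13 and 16 enter as purchased building blocks.

Steps most likely to fail:

1. Step 11 (Proposed new method). The risk is insufficient facial selectivity at the β-carbon, because catalyst control can be diluted by uncatalysed closure or by reversible ring opening of the product. Fallback with known chemistry: setting out from 19, the ring is closed under thermodynamic control with NaOAc in EtOH at 50 °C (classical base-mediated cyclization of 2'-hydroxy-α-arylchalcones to trans-3-arylflavanones). This should give 21 together with its (2S,3R,2''R) diastereomer F1. Because the C2'' centre is fixed, the two are diastereomers and are separated by chromatography. F1 is returned to the same base, re-equilibrated through the open chalcone and recycled. The route is rejoined at 21.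

2. Step 9. The risk is arylation of the electron-rich acrylic system at its β-carbon, or acid-induced loss of benzyl groups, competing with acylation at the hindered acyl carbon. Fallback: setting out from enal 14 and arene 16, the ketone is made with a nucleophilic aryl reagent instead of an electrophilic acyl reagent. Arene 16 is brominated with N-bromosuccinimide in CH2Cl2 at −78 °C to 2-bromo-1,3,5-tris(benzyloxy)benzene F2. Bromine–lithium exchange with n-BuLi in THF at −78 °C and transmetalation with CeCl3 give a weakly basic aryl cerium reagent. It should add to the aldehyde of 14 in preference to the deactivated flavanone ketone, giving the allylic alcohol (E)-2-[(2R)-5,7-bis(benzyloxy)-2-[4-(benzyloxy)phenyl]-4-oxochroman-8-yl]-3-[3,4-bis(benzyloxy)phenyl]-1-[2,4,6-tris(benzyloxy)phenyl]prop-2-en-1-ol F3. Oxidation with Dess–Martin periodinane (NaHCO3, CH2Cl2) rejoins the route at 18.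

3. Step 5. The risk is erosion of enantioselectivity on this doubly ortho-substituted aryl ketone, by uncatalysed closure or by acid-induced ring opening and reclosure during the hot decarboxylation. Fallback: setting out from 5 and 7, Claisen–Schmidt condensation (KOH, EtOH, rt) gives (E)-1-[3-allyl-4,6-bis(benzyloxy)-2-hydroxyphenyl]-3-[4-(benzyloxy)phenyl]prop-2-en-1-one F4. Cyclization with NaOAc in refluxing EtOH gives racemic 8-allyl-5,7-bis(benzyloxy)-2-[4-(benzyloxy)phenyl]chroman-4-one F5. Kinetic resolution by asymmetric transfer hydrogenation with RuCl(p-cymene)[(S,S)-TsDPEN] in HCO2H/Et3N should reduce the (2S)-enantiomer to (2S,4S)-8-allyl-5,7-bis(benzyloxy)-2-[4-(benzyloxy)phenyl]chroman-4-ol F6. The unreacted (2R)-ketone is separated by chromatography, rejoining the route at 10.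

**Further compounds**

F1 | step 11 | (2S,3R)-5,7-bis(benzyloxy)-3-[(2R)-7-(benzyloxy)-2-[4-(benzyloxy)phenyl]-5-hydroxy-4-oxochroman-8-yl]-2-[3,4-bis(benzyloxy)phenyl]chroman-4-one | O=C1C[C@H](c2ccc(OCc3ccccc3)cc2)Oc2c1c(O)cc(OCc1ccccc1)c2[C@H]1C(=O)c2c(OCc3ccccc3)cc(OCc3ccccc3)cc2O[C@@H]1c1ccc(OCc2ccccc2)c(OCc2ccccc2)c1
F2 | step 9 | 2-bromo-1,3,5-tris(benzyloxy)benzene | Brc1c(OCc2ccccc2)cc(OCc2ccccc2)cc1OCc1ccccc1
F3 | step 9 | (E)-2-[(2R)-5,7-bis(benzyloxy)-2-[4-(benzyloxy)phenyl]-4-oxochroman-8-yl]-3-[3,4-bis(benzyloxy)phenyl]-1-[2,4,6-tris(benzyloxy)phenyl]prop-2-en-1-ol (both carbinol epimers) | OC(c1c(OCc2ccccc2)cc(OCc2ccccc2)cc1OCc1ccccc1)/C(=C/c1ccc(OCc2ccccc2)c(OCc2ccccc2)c1)c1c(OCc2ccccc2)cc(OCc2ccccc2)c2c1O[C@@H](c1ccc(OCc3ccccc3)cc1)CC2=O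
F4 | step 5 | (E)-1-[3-allyl-4,6-bis(benzyloxy)-2-hydroxyphenyl]-3-[4-(benzyloxy)phenyl]prop-2-en-1-one | O=C(/C=C/c1ccc(OCc2ccccc2)cc1)c1c(O)c(CC=C)c(OCc2ccccc2)cc1OCc1ccccc1
F5 | step 5 | racemic 8-allyl-5,7-bis(benzyloxy)-2-[4-(benzyloxy)phenyl]chroman-4-one | O=C1CC(c2ccc(OCc3ccccc3)cc2)Oc2c1c(OCc1ccccc1)cc(OCc1ccccc1)c2CC=C
F6 | step 5 | (2S,4S)-8-allyl-5,7-bis(benzyloxy)-2-[4-(benzyloxy)phenyl]chroman-4-ol | O[C@H]1C[C@@H](c2ccc(OCc3ccccc3)cc2)Oc2c1c(OCc1ccccc1)cc(OCc1ccccc1)c2CC=C
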